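**Retrosynthetic overview** (chromene numbering throughout, also for the open precursor: ring A = benzene C4a/C5/C6/C7/C8/C8a, ring B = pyran O1/C2/C3/C4/C4a/C8a)
1. Ring B is cut last at O1–C2 and C4–C4a: target 15 ⇒ resorcinol ketone 12 + prenal 13, because O1–C2(CH3)2–C3=C4 is one prenal unit. The plan rests on the prenyl group already sitting on C8, so C4a is the only unsubstituted carbon ortho to the O1 phenol, and on the C7 hydroxyl being hydrogen-bonded to the C6 ketone.
2. 12 ⇒ tris-MOM ketone 11 ⇒ cut of the C6–C(=O) bond: C4-lithiated 5 + N-methoxy-N-methylamide 8 of MOM-protected phloretic acid.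
3. 5 ⇒ resorcinol bis-MOM ether 2 + prenyl bromide 3 (C8–CH2 bond, lithiation between the two oxygens); 8 ⇒ phloretic acid 6.
4. Ring order: ring A and the 4-hydroxyphenyl ring are bought; ring B is the only ring made, in the last step.

Key step: step 7

Remark: the target has no stereocentre and its ring alkene C3=C4 is cis by necessity, so no stereocontrol is needed; the 4-hydroxyphenyl monophenol is assumed to stay inert towards prenal under amine-salt catalysis and is left unprotected in the key step.

**Step 1**
Reactants: 1 resorcinol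
Product: 2 1,3-bis(methoxymethoxy)benzene
Conditions: NaH, MOMCl, DMF, 0 °C to rt
Reagents that add atoms: chloromethyl methyl ether (MOMCl), COCCl
Why: Williamson-type O-alkylation of the bis-phenoxide with the reactive α-chloro ether gives the bis-acetal, whose MOM groups later direct both lithiations.

**Step 2**
Reactants: 2 1,3-bis(methoxymethoxy)benzene; 3 prenyl bromide (1-bromo-3-methylbut-2-ene)
Product: 5 1,3-bis(methoxymethoxy)-2-(3-methylbut-2-en-1-yl)benzene, via C2 aryllithium 4 (not isolated)
Conditions: n-BuLi, THF, 0 °C to rt; then CuI (10 mol %), 3, −78 °C to rt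
Reagents that add atoms: none
Why: Directed ortho-metalation removes the C2 proton flanked and coordinated by both OMOM groups, and the aryllithium, relayed through an arylcopper species, displaces bromide at the primary carbon of 3 (SN2 allylic substitution), placing the prenyl group between the two oxygens.

**Step 3**
Reactants: 6 phloretic acid (3-(4-hydroxyphenyl)propanoic acid)
Product: 7 3-(4-hydroxyphenyl)-N-methoxy-N-methylpropanamide
Conditions: MeNH(OMe)·HCl, EDC·HCl, HOBt, N-methylmorpholine, CH2Cl2/DMF, 0 °C to rt
Reagents that add atoms: N,O-dimethylhydroxylamine hydrochloride, CNOC.Cl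
Why: Carbodiimide-mediated amide coupling through the HOBt active ester, which the hydroxylamine nitrogen attacks much faster than the phenol oxygen, so the phenol needs no protection here.

**Step 4**
Reactants: 7 3-(4-hydroxyphenyl)-N-methoxy-N-methylpropanamide
Product: 8 N-methoxy-3-[4-(methoxymethoxy)phenyl]-N-methylpropanamide
Conditions: NaH (1.05 equiv), MOMCl, DMF, 0 °C to rt
Reagents that add atoms: chloromethyl methyl ether (MOMCl), COCCl
Why: Williamson-type O-alkylation of the sodium phenoxide masks the only acidic proton that would quench the aryllithium of step 5, and one equivalent of base leaves the amide α-protons untouched.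

**Step 5**
Reactants: 5 1,3-bis(methoxymethoxy)-2-(3-methylbut-2-en-1-yl)benzene; 8 N-methoxy-3-[4-(methoxymethoxy)phenyl]-N-methylpropanamide
Product: 11 1-[2,4-bis(methoxymethoxy)-3-(3-methylbut-2-en-1-yl)phenyl]-3-[4-(methoxymethoxy)phenyl]propan-1-one, via C4 aryllithium 9 (not isolated), via tetrahedral lithium alkoxide 10 (not isolated)
Conditions: n-BuLi, TMEDA, THF, −20 to 0 °C; then 8, −78 to 0 °C; then H2O
Reagents that add atoms: none
Why: Directed ortho-metalation of 5 can only take place at C4 (equivalent to C6), the remaining position ortho to an OMOM group, and the aryllithium adds once to the N-methoxy-N-methylamide (Weinreb ketone synthesis) because chelated adduct 10 survives until aqueous work-up.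

**Step 6**
Reactants: 11 1-[2,4-bis(methoxymethoxy)-3-(3-methylbut-2-en-1-yl)phenyl]-3-[4-(methoxymethoxy)phenyl]propan-1-one
Product: 12 1-[2,4-dihydroxy-3-(3-methylbut-2-en-1-yl)phenyl]-3-(4-hydroxyphenyl)propan-1-one
Conditions: 3 M aq. HCl, MeOH, 40 °C
Reagents that add atoms: none
Why: Acid-catalysed transacetalisation of the three MOM ethers to methanol (acetal cleavage) frees the phenols, with dilute acid and moderate temperature chosen so that protonation of the trisubstituted prenyl alkene stays slower than acetal cleavage.

**Step 7**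
Reactants: 12 1-[2,4-dihydroxy-3-(3-methylbut-2-en-1-yl)phenyl]-3-(4-hydroxyphenyl)propan-1-one; 13 prenal (3-methylbut-2-enal)
Product: 15 1-[7-hydroxy-2,2-dimethyl-8-(3-methylbut-2-en-1-yl)-2H-chromen-6-yl]-3-(4-hydroxyphenyl)propan-1-one, via vinyl ortho-quinone methide 14 (not isolated)
Conditions: ethylenediammonium diacetate (20 mol %), 13 (slow addition, excess), toluene, 110 °C
Reagents that add atoms: none
Why: Ethylenediammonium diacetate converts prenal 13 into an iminium ion, ring carbon C4a of 12 (ortho to the O1 phenol, para to the C7 hydroxyl) adds to its carbon in a Knoevenagel-type C-alkylation that forms C4–C4a, and loss of the amine leaves vinyl ortho-quinone methide 14. The closest known reaction type is the amine-salt-catalysed condensation of resorcinols and acylresorcinols with α,β-unsaturated aldehydes to 2H-chromenes, a formal [3+3] annulation. Ring B then closes by a thermal disrotatory oxa-6π electrocyclisation of the 1-oxatriene O1=C8a–C4a=C4–C3=C2 of 14, which forms O1–C2 and re-aromatises ring A. No stereocentre arises, since C2 carries two methyl groups and the C3=C4 alkene is cis within the ring. The step needs linear fusion through O1 and C4a, and this is secured by the prenyl group at C8, which blocks the other carbon ortho to O1, and by the hydrogen bond from the C7 hydroxyl to the C6 ketone, which takes that oxygen out of play. The 4-hydroxyphenyl ring, a plain monophenol, is too poor a nucleophile for the iminium ion, and the ketone chain and the prenyl alkene have no reaction channel at this near-neutral pH.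

**Compound list**
1 | resorcinol (benzene-1,3-diol) | Oc1cccc(O)c1 | starting material
2 | 1,3-bis(methoxymethoxy)benzene | COCOc1cccc(OCOC)c1 | intermediate
3 | prenyl bromide (1-bromo-3-methylbut-2-ene) | CC(C)=CCBr | starting material
4 | 2,6-bis(methoxymethoxy)phenyllithium (C2 aryllithium, not isolated) | [Li]c1c(OCOC)cccc1OCOC | intermediate
5 | 1,3-bis(methoxymethoxy)-2-(3-methylbut-2-en-1-yl)benzene | COCOc1cccc(OCOC)c1CC=C(C)C | intermediate
6 | phloretic acid (3-(4-hydroxyphenyl)propanoic acid) | O=C(O)CCc1ccc(O)cc1 | starting material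
7 | 3-(4-hydroxyphenyl)-N-methoxy-N-methylpropanamide | CON(C)C(=O)CCc1ccc(O)cc1 | intermediate
8 | N-methoxy-3-[4-(methoxymethoxy)phenyl]-N-methylpropanamide | CON(C)C(=O)CCc1ccc(OCOC)cc1 | intermediate
9 | [2,4-bis(methoxymethoxy)-3-(3-methylbut-2-en-1-yl)phenyl]lithium (C4 aryllithium, not isolated) | [Li]c1ccc(OCOC)c(CC=C(C)C)c1OCOC | intermediate
10 | lithium 1-[2,4-bis(methoxymethoxy)-3-(3-methylbut-2-en-1-yl)phenyl]-1-[methoxy(methyl)amino]-3-[4-(methoxymethoxy)phenyl]propan-1-olate (racemic, not isolated) | COCOc1ccc(CCC(O[Li])(N(C)OC)c2ccc(OCOC)c(CC=C(C)C)c2OCOC)cc1 | intermediate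
11 | 1-[2,4-bis(methoxymethoxy)-3-(3-methylbut-2-en-1-yl)phenyl]-3-[4-(methoxymethoxy)phenyl]propan-1-one | COCOc1ccc(CCC(=O)c2ccc(OCOC)c(CC=C(C)C)c2OCOC)cc1 | intermediate
12 | 1-[2,4-dihydroxy-3-(3-methylbut-2-en-1-yl)phenyl]-3-(4-hydroxyphenyl)propan-1-one (2',4',4-trihydroxy-3'-prenyldihydrochalcone) | CC(C)=CCc1c(O)ccc(C(=O)CCc2ccc(O)cc2)c1O | intermediate
13 | prenal (3-methylbut-2-enal) | CC(C)=CC=O | starting material
14 | 2-hydroxy-3-[3-(4-hydroxyphenyl)propanoyl]-5-(3-methylbut-2-en-1-ylidene)-1-(3-methylbut-2-en-1-yl)cyclohexa-1,3-dien-6-one (vinyl ortho-quinone methide, not isolated) | CC(C)=CCC1=C(O)C(C(=O)CCc2ccc(O)cc2)=CC(=CC=C(C)C)C1=O | intermediate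
15 | 1-[7-hydroxy-2,2-dimethyl-8-(3-methylbut-2-en-1-yl)-2H-chromen-6-yl]-3-(4-hydroxyphenyl)propan-1-one | CC(C)=CCc1c(O)c(C(=O)CCc2ccc(O)cc2)cc2c1OC(C)(C)C=C2 | target

**Totals**
Total step count: 7.
Longest linear sequence: 5 steps (steps 1, 2, 5, 6, 7; the branch from 6 through steps 3 and 4 joins at step 5 and is equally long).

**Steps most likely to fail**

Step 7 (key step). The acyl group deactivates ring A, so C-alkylation at C4a may be slower than the amine-catalysed self-condensation of prenal, and the aldehyde may be used up before the ring closes. The fallback builds the same ring from an aryl propargyl ether; it sets out from 12 and comes back at 15. The most acidic non-chelated phenol of 12 (the future O1) would be alkylated with 3-chloro-3-methylbut-1-yne (K2CO3, KI, CuI cat., acetone, 56 °C) to give 1-{2-hydroxy-4-[(2-methylbut-3-yn-2-yl)oxy]-3-(3-methylbut-2-en-1-yl)phenyl}-3-(4-hydroxyphenyl)propan-1-one F1. Heating F1 in N,N-diethylaniline at about 150 °C should bring about an aromatic propargyl Claisen rearrangement to C4a (C8 is blocked), enolisation, a 1,5-hydrogen shift to the same quinone methide 14 and oxa-6π closure to 15.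

Step 5. Deprotonation of the doubly activated benzylic-allylic CH2 of the prenyl group may compete with ring metalation, and the hindered aryllithium may enolise the amide instead of adding to it. The fallback replaces C–H metalation by bromine–lithium exchange; it sets out from 2 and comes back at aryllithium 9, which is carried on to 11 as in step 5. Compound 2 would be brominated para to one MOM ether (NBS, MeCN, 0 °C) to 1-bromo-2,4-bis(methoxymethoxy)benzene F2. LiN(i-Pr)2 (THF, −78 °C) would remove the proton between the two oxygens to give 3-bromo-2,6-bis(methoxymethoxy)phenyllithium F3, which is not isolated but prenylated with 3 (CuI cat.) to 1-bromo-2,4-bis(methoxymethoxy)-3-(3-methylbut-2-en-1-yl)benzene F4. Exchange with n-BuLi (THF, −78 °C), far faster than any deprotonation, then gives 9, and 8 is added at once.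

Step 6. Protonation of the prenyl alkene may lead to cyclisation onto a flanking phenol (2,2-dimethylchroman formation) or to hydration before the last MOM ether has gone. The fallback reaches 12 without any acid after the prenyl group is in place; it sets out from 1 and 6 and comes back at 12. Friedel–Crafts acylation of 1 with 6 (BF3·OEt2, 85 °C) would give 1-(2,4-dihydroxyphenyl)-3-(4-hydroxyphenyl)propan-1-one F5. Selective O-alkylation of its most acidic phenol with 3-chloro-3-methylbut-1-yne (K2CO3, KI, CuI cat., acetone, 56 °C) would give 1-{2-hydroxy-4-[(2-methylbut-3-yn-2-yl)oxy]phenyl}-3-(4-hydroxyphenyl)propan-1-one F6. Semihydrogenation (H2, Pd on CaCO3 poisoned with Pb(OAc)2, quinoline, EtOAc, rt) would give 1-{2-hydroxy-4-[(2-methylbut-3-en-2-yl)oxy]phenyl}-3-(4-hydroxyphenyl)propan-1-one F7. Heating F7 (N,N-diethylaniline, about 140 °C) should deliver 12 by an aromatic Claisen rearrangement to the carbon between the two oxygens, the site favoured by the chelated ketone.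

**Further compounds**
F1 | step 7 | 1-{2-hydroxy-4-[(2-methylbut-3-yn-2-yl)oxy]-3-(3-methylbut-2-en-1-yl)phenyl}-3-(4-hydroxyphenyl)propan-1-one | CC(C)=CCc1c(OC(C)(C)C#C)ccc(C(=O)CCc2ccc(O)cc2)c1O
F2 | step 5 | 1-bromo-2,4-bis(methoxymethoxy)benzene | COCOc1ccc(Br)c(OCOC)c1
F3 | step 5 | 3-bromo-2,6-bis(methoxymethoxy)phenyllithium | [Li]c1c(OCOC)ccc(Br)c1OCOC
F4 | step 5 | 1-bromo-2,4-bis(methoxymethoxy)-3-(3-methylbut-2-en-1-yl)benzene | COCOc1ccc(Br)c(OCOC)c1CC=C(C)C
F5 | step 6 | 1-(2,4-dihydroxyphenyl)-3-(4-hydroxyphenyl)propan-1-one | O=C(CCc1ccc(O)cc1)c1ccc(O)cc1O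
F6 | step 6 | 1-{2-hydroxy-4-[(2-methylbut-3-yn-2-yl)oxy]phenyl}-3-(4-hydroxyphenyl)propan-1-one | C#CC(C)(C)Oc1ccc(C(=O)CCc2ccc(O)cc2)c(O)c1
F7 | step 6 | 1-{2-hydroxy-4-[(2-methylbut-3-en-2-yl)oxy]phenyl}-3-(4-hydroxyphenyl)propan-1-one | C=CC(C)(C)Oc1ccc(C(=O)CCc2ccc(O)cc2)c(O)c1
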